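**Plan**
Cuts: ring C at O1–C2 and C3–C4; the C4–C4a bond; the two carbon–carbon bonds that turn a carboxyl carbon into the isopropenyl group at C8''; and, centrally, the benzylic C1''–C2'' bond.
Enabling feature: O1, C8a, C8, C1'', the stereocentre C2'' and the isopropenyl carbon C8'' form an unbroken six-atom chain. Ring A and the side chain can therefore be joined as a 3-substituted dihydrocoumarin with C8'' as lactone carbonyl and O1 as ring oxygen.
Forward: ring A is bought as phloroglucinaldehyde and made into a silyl ether/benzylic acetate. A carbene-catalysed [4+2] with an acyl imidazole closes the temporary lactone ring, the lactone is opened, C8'' becomes the isopropenyl group, and the phenol set free (O1) steers formylation to C4a.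
Ring B is bought and arrives as an α-allyloxy ketone by aldol addition; oxidation and cyclodehydration close ring C last. Five allyl ethers then fall under neutral conditions, because acid would endanger the isopropenyl group and the tertiary alcohol.
The only stereocentre, C2'' (R), comes from the chiral triazolium-derived carbene in the annulation and afterwards meets only weakly basic or non-basic reagents.
Key step: step 8

Assumption: the (5aS,10bR) triazolium salt is taken to leave the Si face of the enolate carbon open, which gives the (R)-lactone. If the sense of induction proves opposite, the equally available (5aR,10bS) salt is used.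

**Route**

Step 1
Reactants: 1 2,4,6-trihydroxybenzaldehyde
Product: 2 2,4-bis(allyloxy)-6-hydroxybenzaldehyde
Conditions: allyl bromide (2.1 equiv), K2CO3, acetone, rt to 40 °C
Reagents that add atoms: allyl bromide, C=CCBr
Why: Williamson etherification alkylates the para hydroxyl and one ortho hydroxyl, while the last ortho hydroxyl is held in a hydrogen bond to the formyl oxygen, stays free and so marks the future O1.

Step 2
Reactants: 2 2,4-bis(allyloxy)-6-hydroxybenzaldehyde
Product: 3 2,4-bis(allyloxy)-6-(tert-butyldimethylsilyloxy)benzaldehyde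
Conditions: tBuMe2SiCl, imidazole, DMF, rt
Reagents that add atoms: tert-butyldimethylsilyl chloride, CC(C)(C)[Si](C)(C)Cl
Why: Imidazole-promoted silylation places the only fluoride-labile group of ring A on the oxygen that is to become O1.

Step 3
Reactants: 3 2,4-bis(allyloxy)-6-(tert-butyldimethylsilyloxy)benzaldehyde
Product: 4 [2,4-bis(allyloxy)-6-(tert-butyldimethylsilyloxy)phenyl]methanol
Conditions: iBu2AlH, CH2Cl2, −78 °C; aq. potassium sodium tartrate
Reagents that add atoms: none
Why: Hydride reduction at low temperature passes through a covalent aluminium alkoxide, which should suppress migration of the neighbouring silyl group to the benzylic oxygen.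

Step 4
Reactants: 4 [2,4-bis(allyloxy)-6-(tert-butyldimethylsilyloxy)phenyl]methanol
Product: 5 2,4-bis(allyloxy)-6-(tert-butyldimethylsilyloxy)benzyl acetate
Conditions: Ac2O, Et3N, 4-dimethylaminopyridine (cat.), CH2Cl2, 0 °C; Et3N-deactivated silica
Reagents that add atoms: acetic anhydride, CC(=O)OC(C)=O
Why: Nucleophile-catalysed acetylation under basic conditions installs a leaving group that, unlike a halide, can still be handled on this very electron-rich benzylic carbon.

Step 5
Reactants: 6 glutaric anhydride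
Product: 8 6,6-dimethyloxan-2-one, via 5-hydroxy-5-methylhexanoic acid 7 (not isolated)
Conditions: MeMgBr (2.2 equiv), THF, −30 °C to rt; then 2 M HCl
Reagents that add atoms: methylmagnesium bromide, C[Mg]Br
Why: In this double Grignard addition to a cyclic anhydride the first methyl opens the ring to a keto carboxylate, the ketone takes the second methyl while the carboxylate is inert, and the hydroxy acid lactonises on acidification.

Step 6
Reactants: 8 6,6-dimethyloxan-2-one
Product: 11 5-methyl-5-(triethylsilyloxy)hexanoic acid, via potassium 5-hydroxy-5-methylhexanoate 9 (not isolated), via triethylsilyl ester triethylsilyl ether 10 (not isolated)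
Conditions: KOH (1.0 equiv), MeOH, rt, evaporate; Et3SiCl, imidazole, 4-dimethylaminopyridine (cat.), DMF, rt; then MeOH–H2O, 0 °C, pH 5 work-up
Reagents that add atoms: potassium hydroxide, [K+].[OH-]; triethylsilyl chloride, CC[Si](Cl)(CC)CC
Why: Saponification holds the hydroxy acid as its non-lactonising carboxylate, exhaustive silylation caps both oxygens, and only the far more labile silyl ester is hydrolysed in aqueous methanol.

Step 7
Reactants: 11 5-methyl-5-(triethylsilyloxy)hexanoic acid
Product: 12 1-[5-methyl-5-(triethylsilyloxy)hexanoyl]imidazole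
Conditions: 1,1'-carbonyldiimidazole, CH2Cl2, rt
Reagents that add atoms: 1,1'-carbonyldiimidazole, O=C(n1ccnc1)n1ccnc1
Why: Carbonyldiimidazole activation, driven by loss of CO2, should give an isolable N-acylimidazole under neutral conditions that leave the tertiary silyl ether intact.

Step 8
Reactants: 5 2,4-bis(allyloxy)-6-(tert-butyldimethylsilyloxy)benzyl acetate; 12 1-[5-methyl-5-(triethylsilyloxy)hexanoyl]imidazole
Product: 15 (3R)-5,7-bis(allyloxy)-3-[3-methyl-3-(triethylsilyloxy)butyl]-3,4-dihydro-2H-chromen-2-one, via ortho-quinone methide 13 (not isolated), via azolium enolate 14 (not isolated)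
Conditions: (5aS,10bR)-2-mesityl-5a,10b-dihydro-4H,6H-indeno[2,1-b][1,2,4]triazolo[4,3-d][1,4]oxazin-2-ium tetrafluoroborate (15 mol %), CsF, 18-crown-6, 4 Å molecular sieves, THF, −20 °C to rt; 12 in excess
Reagents that add atoms: none
Why: CsF cleaves the aryl silyl ether of 5 and the phenoxide expels acetate by 1,4-elimination to give 13, while the carbene freed from the triazolium salt is acylated by 12 and the acyl azolium is deprotonated to the (Z)-enolate 14. C2'' of 14 adds in Michael fashion to the exocyclic CH2 (C1'') of 13, which rearomatises ring A, and the O1 phenoxide then attacks the acyl azolium carbon C8'' in a 6-exo-trig lactonisation that releases the carbene. The closest known reaction type is the carbene-catalysed enantioselective formal [4+2] annulation of fluoride-generated ortho-quinone methides with enolates from acyl imidazoles, which gives 3-substituted dihydrocoumarins. The fused aminoindanol backbone and the N-mesityl group shield one face of 14, so 13 should approach the Si face of C2'' and set the (R) configuration. Chemoselectivity rests on the substrate: ring A carries a single silyl ether, the allyl ethers on the future O5 and O7 are inert to fluoride so that no para-quinone methide or second ortho-quinone methide can form, excess fluoride is harmless, and the tertiary triethylsilyl ether is spared because a tertiary alkoxide is a far poorer leaving group than a phenoxide under anhydrous fluoride. The two donor oxygens speed up loss of acetate and lengthen the life of 13 at the price of lower electrophilicity, which the excess of 12 and slow warming address, and the low temperature limits base-mediated enolisation of the acidic C3–H of 15.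

Step 9
Reactants: 15 (3R)-5,7-bis(allyloxy)-3-[3-methyl-3-(triethylsilyloxy)butyl]-3,4-dihydro-2H-chromen-2-one
Product: 16 (2R)-2-[2,4-bis(allyloxy)-6-hydroxybenzyl]-N-methoxy-N,5-dimethyl-5-(triethylsilyloxy)hexanamide
Conditions: MeNH(OMe)·HCl, AlMe3, CH2Cl2, 0 °C (premixed); then 15, 0 °C to rt; aq. potassium sodium tartrate
Reagents that add atoms: N,O-dimethylhydroxylamine hydrochloride, CNOC.Cl
Why: In this Weinreb aminolysis the preformed, weakly basic aluminium amide opens the activated aryl ester without enolising C2'' and sets O1 free as the only phenol of the molecule.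

Step 10
Reactants: 16 (2R)-2-[2,4-bis(allyloxy)-6-hydroxybenzyl]-N-methoxy-N,5-dimethyl-5-(triethylsilyloxy)hexanamide
Product: 17 (3R)-3-[2,4-bis(allyloxy)-6-hydroxybenzyl]-6-methyl-6-(triethylsilyloxy)heptan-2-one
Conditions: MeMgBr (4 equiv), THF, 0 °C; aq. NH4Cl
Reagents that add atoms: methylmagnesium bromide, C[Mg]Br
Why: Grignard addition to the Weinreb amide stops at the chelated tetrahedral adduct after the phenol has consumed one equivalent, so the ketone appears only on quenching and C2'' is never exposed to base as a ketone.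

Step 11
Reactants: 17 (3R)-3-[2,4-bis(allyloxy)-6-hydroxybenzyl]-6-methyl-6-(triethylsilyloxy)heptan-2-one
Product: 18 3,5-bis(allyloxy)-2-[(2R)-5-methyl-2-(prop-1-en-2-yl)-5-(triethylsilyloxy)hexyl]phenol
Conditions: Cp2TiMe2 (3.5 equiv), toluene–THF, 70 °C, dark; then NaHCO3, MeOH–H2O, 40 °C
Reagents that add atoms: dimethyltitanocene, [CH3-].[CH3-].[Ti+4].c1cc[cH-]c1.c1cc[cH-]c1
Why: In the Petasis methylenation the thermally formed titanocene methylidene is non-basic, so the epimerisable centre next to the ketone is retained, the excess reagent covers the phenolic proton, and the aqueous treatment returns the phenol.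

Step 12
Reactants: 18 3,5-bis(allyloxy)-2-[(2R)-5-methyl-2-(prop-1-en-2-yl)-5-(triethylsilyloxy)hexyl]phenol
Product: 19 4,6-bis(allyloxy)-2-hydroxy-3-[(2R)-5-methyl-2-(prop-1-en-2-yl)-5-(triethylsilyloxy)hexyl]benzaldehyde
Conditions: MgCl2, Et3N, paraformaldehyde, THF, reflux; aq. NH4Cl
Reagents that add atoms: paraformaldehyde (as formaldehyde), C=O
Why: In the Casnati–Skattebøl ortho-formylation the magnesium phenoxide delivers formaldehyde within a chelate to the only free ortho carbon C4a, a second formaldehyde oxidises the hydroxymethyl stage by hydride transfer, and C6, para to O1, should stay untouched.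

Step 13
Reactants: 19 4,6-bis(allyloxy)-2-hydroxy-3-[(2R)-5-methyl-2-(prop-1-en-2-yl)-5-(triethylsilyloxy)hexyl]benzaldehyde
Product: 20 4,6-bis(allyloxy)-2-(tert-butyldimethylsilyloxy)-3-[(2R)-5-methyl-2-(prop-1-en-2-yl)-5-(triethylsilyloxy)hexyl]benzaldehyde
Conditions: tBuMe2SiOSO2CF3, 2,6-lutidine, CH2Cl2, 0 °C
Reagents that add atoms: tert-butyldimethylsilyl trifluoromethanesulfonate, CC(C)(C)[Si](C)(C)OS(=O)(=O)C(F)(F)F
Why: Silylation with the silyl triflate overcomes the hydrogen bond and the two flanking substituents and masks O1, so the aldehyde is not deactivated as a phenoxide in the aldol step.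

Step 14
Reactants: 21 2,4-dihydroxyacetophenone
Product: 22 2,4-bis(allyloxy)acetophenone
Conditions: allyl bromide (3 equiv), K2CO3, DMF, 60 °C
Reagents that add atoms: allyl bromide, C=CCBr
Why: Williamson etherification with excess halide and heating also alkylates the chelated ortho hydroxyl.

Step 15
Reactants: 22 2,4-bis(allyloxy)acetophenone
Product: 23 2-[2,4-bis(allyloxy)phenyl]-2,2-dimethoxyethanol
Conditions: PhI(OAc)2, KOH, MeOH, 0 °C to rt
Reagents that add atoms: methanol, CO
Why: In the Moriarty α-hydroxylation the enolate attacks trivalent iodine, methoxide adds to the carbonyl, and displacement of iodobenzene through a methoxy epoxide gives the α-hydroxy dimethyl ketal without touching the allyl ethers or the arene.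

Step 16
Reactants: 23 2-[2,4-bis(allyloxy)phenyl]-2,2-dimethoxyethanol
Product: 25 2-(allyloxy)-1-[2,4-bis(allyloxy)phenyl]ethanone, via allyl ether dimethyl ketal 24 (not isolated)
Conditions: NaH, allyl bromide, THF–DMF, 0 °C to rt; then 1 M HCl, THF, rt
Reagents that add atoms: allyl bromide, C=CCBr; water, O
Why: Williamson allylation of the primary alcohol is free of enolisation problems because the ketone is still masked, and the aryl-stabilised ketal is then hydrolysed by dilute acid that leaves allyl ethers alone.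

Step 17
Reactants: 20 4,6-bis(allyloxy)-2-(tert-butyldimethylsilyloxy)-3-[(2R)-5-methyl-2-(prop-1-en-2-yl)-5-(triethylsilyloxy)hexyl]benzaldehyde; 25 2-(allyloxy)-1-[2,4-bis(allyloxy)phenyl]ethanone
Product: 27 2-(allyloxy)-3-{4,6-bis(allyloxy)-2-(tert-butyldimethylsilyloxy)-3-[(2R)-5-methyl-2-(prop-1-en-2-yl)-5-(triethylsilyloxy)hexyl]phenyl}-1-[2,4-bis(allyloxy)phenyl]-3-hydroxypropan-1-one (diastereomer mixture at the two new centres), via lithium enolate 26 (not isolated)
Conditions: 25, LiN(SiMe3)2, THF, −78 °C; then 20, −78 °C; AcOH quench at −78 °C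
Reagents that add atoms: none
Why: Aldol addition of the chelated lithium (Z)-enolate forms C3–C4, the cold acidic quench limits retro-aldol and silyl migration, and the two new centres need no control because both become sp2 carbons of ring C.

Step 18
Reactants: 27 aldol adduct (diastereomer mixture)
Product: 28 2-(allyloxy)-1-{4,6-bis(allyloxy)-2-(tert-butyldimethylsilyloxy)-3-[(2R)-5-methyl-2-(prop-1-en-2-yl)-5-(triethylsilyloxy)hexyl]phenyl}-3-[2,4-bis(allyloxy)phenyl]propane-1,3-dione
Conditions: Dess–Martin periodinane (1.3 equiv), NaHCO3, CH2Cl2, 0 °C to rt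
Reagents that add atoms: none
Why: Buffered Dess–Martin oxidation turns the acid-sensitive benzylic β-hydroxy ketone into the 1,3-diketone without dehydration and without touching the six alkenes.

Step 19
Reactants: 28 2-allyloxy-1,3-diketone
Product: 30 3,5,7-tris(allyloxy)-2-[2,4-bis(allyloxy)phenyl]-8-[(2R)-5-hydroxy-5-methyl-2-(prop-1-en-2-yl)hexyl]-4H-chromen-4-one, via desilylated hydroxyaryl diketone 29 (not isolated)
Conditions: Bu4NF (3 equiv), THF, 0 °C to rt; then AcOH, 45 °C
Reagents that add atoms: none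
Why: Fluoride removes the aryl and the tertiary silyl group; after acidification the O1 phenol adds 6-exo-trig to the ring B carbonyl C2, and the hemiketal, whose ionisation the 2,4-dialkoxyphenyl group assists, loses water as in the closing stage of a Baker–Venkataraman flavone synthesis, the still allylated 2'-oxygen allowing only this mode of closure.

Step 20
Reactants: 30 penta-O-allyl kushenol G
Product: 31 kushenol G
Conditions: Pd(PPh3)4 (10 mol %), morpholine (excess), degassed THF, rt, argon; pH 5 work-up
Reagents that add atoms: none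
Why: In this Tsuji–Trost-type deallylation zerovalent palladium ionises each aryl or enol allyl ether to a π-allyl complex that excess morpholine traps faster than ring A can, and the neutral conditions leave the isopropenyl group, the tertiary alcohol and C2'' untouched.

**Compound list**
1 | 2,4,6-trihydroxybenzaldehyde | O=Cc1c(O)cc(O)cc1O | starting material
2 | 2,4-bis(allyloxy)-6-hydroxybenzaldehyde | O=Cc1c(O)cc(OCC=C)cc1OCC=C | intermediate
3 | 2,4-bis(allyloxy)-6-(tert-butyldimethylsilyloxy)benzaldehyde | O=Cc1c(O[Si](C)(C)C(C)(C)C)cc(OCC=C)cc1OCC=C | intermediate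
4 | [2,4-bis(allyloxy)-6-(tert-butyldimethylsilyloxy)phenyl]methanol | OCc1c(O[Si](C)(C)C(C)(C)C)cc(OCC=C)cc1OCC=C | intermediate
5 | 2,4-bis(allyloxy)-6-(tert-butyldimethylsilyloxy)benzyl acetate | CC(=O)OCc1c(O[Si](C)(C)C(C)(C)C)cc(OCC=C)cc1OCC=C | intermediate
6 | glutaric anhydride | O=C1CCCC(=O)O1 | starting material
7 | 5-hydroxy-5-methylhexanoic acid (not isolated) | CC(C)(O)CCCC(=O)O | intermediate
8 | 6,6-dimethyloxan-2-one | CC1(C)CCCC(=O)O1 | intermediate
9 | potassium 5-hydroxy-5-methylhexanoate (not isolated) | CC(C)(O)CCCC(=O)[O-].[K+] | intermediate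
10 | triethylsilyl 5-methyl-5-(triethylsilyloxy)hexanoate (not isolated) | CC[Si](CC)(CC)OC(=O)CCCC(C)(C)O[Si](CC)(CC)CC | intermediate
11 | 5-methyl-5-(triethylsilyloxy)hexanoic acid | CC[Si](CC)(CC)OC(C)(C)CCCC(=O)O | intermediate
12 | 1-[5-methyl-5-(triethylsilyloxy)hexanoyl]imidazole | O=C(CCCC(C)(C)O[Si](CC)(CC)CC)n1ccnc1 | intermediate
13 | 3,5-bis(allyloxy)-6-methylidenecyclohexa-2,4-dien-1-one, the ortho-quinone methide (not isolated) | C=C1C(=O)C=C(OCC=C)C=C1OCC=C | intermediate
14 | (Z)-azolium enolate from 12 and the (5aS,10bR) carbene (not isolated) | CC[Si](CC)(CC)OC(C)(C)CC/C=C(\[O-])c1[n+](-c2c(C)cc(C)cc2C)nc2n1[C@@H]1c3ccccc3C[C@@H]1OC2 | intermediate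
15 | (3R)-5,7-bis(allyloxy)-3-[3-methyl-3-(triethylsilyloxy)butyl]-3,4-dihydro-2H-chromen-2-one | O=C1Oc2cc(OCC=C)cc(OCC=C)c2C[C@H]1CCC(C)(C)O[Si](CC)(CC)CC | intermediate
16 | (2R)-2-[2,4-bis(allyloxy)-6-hydroxybenzyl]-N-methoxy-N,5-dimethyl-5-(triethylsilyloxy)hexanamide | CON(C)C(=O)[C@H](CCC(C)(C)O[Si](CC)(CC)CC)Cc1c(O)cc(OCC=C)cc1OCC=C | intermediate
17 | (3R)-3-[2,4-bis(allyloxy)-6-hydroxybenzyl]-6-methyl-6-(triethylsilyloxy)heptan-2-one | CC(=O)[C@H](CCC(C)(C)O[Si](CC)(CC)CC)Cc1c(O)cc(OCC=C)cc1OCC=C | intermediate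
18 | 3,5-bis(allyloxy)-2-[(2R)-5-methyl-2-(prop-1-en-2-yl)-5-(triethylsilyloxy)hexyl]phenol | C=C(C)[C@H](CCC(C)(C)O[Si](CC)(CC)CC)Cc1c(O)cc(OCC=C)cc1OCC=C | intermediate
19 | 4,6-bis(allyloxy)-2-hydroxy-3-[(2R)-5-methyl-2-(prop-1-en-2-yl)-5-(triethylsilyloxy)hexyl]benzaldehyde | C=C(C)[C@H](CCC(C)(C)O[Si](CC)(CC)CC)Cc1c(O)c(C=O)c(OCC=C)cc1OCC=C | intermediate
20 | 4,6-bis(allyloxy)-2-(tert-butyldimethylsilyloxy)-3-[(2R)-5-methyl-2-(prop-1-en-2-yl)-5-(triethylsilyloxy)hexyl]benzaldehyde | C=C(C)[C@H](CCC(C)(C)O[Si](CC)(CC)CC)Cc1c(O[Si](C)(C)C(C)(C)C)c(C=O)c(OCC=C)cc1OCC=C | intermediate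
21 | 2,4-dihydroxyacetophenone | CC(=O)c1ccc(O)cc1O | starting material
22 | 2,4-bis(allyloxy)acetophenone | CC(=O)c1ccc(OCC=C)cc1OCC=C | intermediate
23 | 2-[2,4-bis(allyloxy)phenyl]-2,2-dimethoxyethanol | COC(CO)(OC)c1ccc(OCC=C)cc1OCC=C | intermediate
24 | 2,4-bis(allyloxy)-1-[2-(allyloxy)-1,1-dimethoxyethyl]benzene (not isolated) | COC(COCC=C)(OC)c1ccc(OCC=C)cc1OCC=C | intermediate
25 | 2-(allyloxy)-1-[2,4-bis(allyloxy)phenyl]ethanone | C=CCOCC(=O)c1ccc(OCC=C)cc1OCC=C | intermediate
26 | lithium (Z)-enolate of 25 (not isolated) | [Li+].[O-]/C(=C\OCC=C)c1ccc(OCC=C)cc1OCC=C | intermediate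
27 | aldol adduct, (2R) in the side chain, mixture at the carbinol carbon and the allyloxy-bearing carbon | C=C(C)[C@H](CCC(C)(C)O[Si](CC)(CC)CC)Cc1c(O[Si](C)(C)C(C)(C)C)c(C(O)C(OCC=C)C(=O)c2ccc(OCC=C)cc2OCC=C)c(OCC=C)cc1OCC=C | intermediate
28 | 2-allyloxy-1,3-diketone, (2R) in the side chain, central carbon configurationally labile | C=C(C)[C@H](CCC(C)(C)O[Si](CC)(CC)CC)Cc1c(O[Si](C)(C)C(C)(C)C)c(C(=O)C(OCC=C)C(=O)c2ccc(OCC=C)cc2OCC=C)c(OCC=C)cc1OCC=C | intermediate
29 | desilylated 2-allyloxy-1-(2-hydroxyaryl)-1,3-diketone with free tertiary alcohol (not isolated) | C=C(C)[C@H](CCC(C)(C)O)Cc1c(O)c(C(=O)C(OCC=C)C(=O)c2ccc(OCC=C)cc2OCC=C)c(OCC=C)cc1OCC=C | intermediate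
30 | 3,5,7-tris(allyloxy)-2-[2,4-bis(allyloxy)phenyl]-8-[(2R)-5-hydroxy-5-methyl-2-(prop-1-en-2-yl)hexyl]-4H-chromen-4-one | C=C(C)[C@H](CCC(C)(C)O)Cc1c(OCC=C)cc(OCC=C)c2c(=O)c(OCC=C)c(-c3ccc(OCC=C)cc3OCC=C)oc12 | intermediate
31 | kushenol G, 2-(2,4-dihydroxyphenyl)-3,5,7-trihydroxy-8-[(2R)-5-hydroxy-5-methyl-2-(prop-1-en-2-yl)hexyl]-4H-chromen-4-one | C=C(C)[C@H](CCC(C)(C)O)Cc1c(O)cc(O)c2c(=O)c(O)c(-c3ccc(O)cc3O)oc12 | target

**Step count**
Total step count: 20.
Longest linear sequence: 14 steps (steps 1–4, 8–13 and 17–20).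

**Steps most likely to fail**

Step 8. Conjugate addition to a quinone methide stabilised by two donor oxygens may be sluggish. Imidazole may intercept the quinone methide, and basic fluoride may erode the enantiopurity by enolising the lactone.
Fallback, setting out from 11 and 5 and rejoining at 15:
- The mixed pivalic anhydride of 11 (PivCl, Et3N) is coupled with lithiated (S)-4-benzyloxazolidin-2-one to give (4S)-4-benzyl-3-[5-methyl-5-(triethylsilyloxy)hexanoyl]-1,3-oxazolidin-2-one F1.
- Its chelated chlorotitanium (Z)-enolate (TiCl4, iPr2NEt, CH2Cl2) is alkylated in SN1 fashion by acetate 5, which ionises readily. Attack comes from the face opposite the benzyl group and gives (4S)-4-benzyl-3-{(2R)-2-[2,4-bis(allyloxy)-6-(tert-butyldimethylsilyloxy)benzyl]-5-methyl-5-(triethylsilyloxy)hexanoyl}-1,3-oxazolidin-2-one F2.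
- CsF in DMF then frees the O1 phenoxide, which displaces the auxiliary by 6-exo-trig acyl transfer and gives 15.

Step 17. The addition may reverse at a hindered, electron-rich aldehyde, and the silyl group may migrate from O1 to the new alkoxide, which would block the oxidation.
Fallback, setting out from 20 and 25 and rejoining at 28, so that 27 and step 18 are bypassed:
- Pinnick oxidation of 20 (NaClO2, NaH2PO4, 2-methylbut-2-ene) gives 4,6-bis(allyloxy)-2-(tert-butyldimethylsilyloxy)-3-[(2R)-5-methyl-2-(prop-1-en-2-yl)-5-(triethylsilyloxy)hexyl]benzoic acid F3.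
- Carbodiimide coupling with 1H-benzotriazole gives the corresponding 1-aroylbenzotriazole F4.
- Ketone 25 is C-acylated by it under soft enolisation (MgBr2·OEt2, iPr2NEt, CH2Cl2), which forms C3–C4 directly at the diketone oxidation level.

Step 12. The hydroxymethyl stage may lose water on this electron-rich ring and arylate a second molecule (methylene-bridged dimerisation). Some attack at C6 is also possible.
Fallback, setting out from 18 and rejoining at 19:
- Boronate-templated ortho-hydroxymethylation (PhB(OH)2, paraformaldehyde, propionic acid (cat.), toluene, 90 °C, removal of water) traps the hydroxymethyl phenol as 5,7-bis(allyloxy)-8-[(2R)-5-methyl-2-(prop-1-en-2-yl)-5-(triethylsilyloxy)hexyl]-2-phenyl-4H-1,3,2-benzodioxaborinine F5.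
- Exchange with propane-1,3-diol releases 3,5-bis(allyloxy)-2-(hydroxymethyl)-6-[(2R)-5-methyl-2-(prop-1-en-2-yl)-5-(triethylsilyloxy)hexyl]phenol F6.
- This is oxidised at once with MnO2 in CH2Cl2 to 19.

**Further compounds**
F1 | step 8 | (4S)-4-benzyl-3-[5-methyl-5-(triethylsilyloxy)hexanoyl]-1,3-oxazolidin-2-one | O=C1OC[C@H](Cc2ccccc2)N1C(=O)CCCC(C)(C)O[Si](CC)(CC)CC
F2 | step 8 | (4S)-4-benzyl-3-{(2R)-2-[2,4-bis(allyloxy)-6-(tert-butyldimethylsilyloxy)benzyl]-5-methyl-5-(triethylsilyloxy)hexanoyl}-1,3-oxazolidin-2-one | O=C1OC[C@H](Cc2ccccc2)N1C(=O)[C@H](CCC(C)(C)O[Si](CC)(CC)CC)Cc1c(O[Si](C)(C)C(C)(C)C)cc(OCC=C)cc1OCC=C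
F3 | step 17 | 4,6-bis(allyloxy)-2-(tert-butyldimethylsilyloxy)-3-[(2R)-5-methyl-2-(prop-1-en-2-yl)-5-(triethylsilyloxy)hexyl]benzoic acid | C=C(C)[C@H](CCC(C)(C)O[Si](CC)(CC)CC)Cc1c(O[Si](C)(C)C(C)(C)C)c(C(=O)O)c(OCC=C)cc1OCC=C
F4 | step 17 | 1-{4,6-bis(allyloxy)-2-(tert-butyldimethylsilyloxy)-3-[(2R)-5-methyl-2-(prop-1-en-2-yl)-5-(triethylsilyloxy)hexyl]benzoyl}-1H-benzotriazole | C=C(C)[C@H](CCC(C)(C)O[Si](CC)(CC)CC)Cc1c(O[Si](C)(C)C(C)(C)C)c(C(=O)n2nnc3ccccc32)c(OCC=C)cc1OCC=C
F5 | step 12 | 5,7-bis(allyloxy)-8-[(2R)-5-methyl-2-(prop-1-en-2-yl)-5-(triethylsilyloxy)hexyl]-2-phenyl-4H-1,3,2-benzodioxaborinine | C=C(C)[C@H](CCC(C)(C)O[Si](CC)(CC)CC)Cc1c2OB(c3ccccc3)OCc2c(OCC=C)cc1OCC=C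
F6 | step 12 | 3,5-bis(allyloxy)-2-(hydroxymethyl)-6-[(2R)-5-methyl-2-(prop-1-en-2-yl)-5-(triethylsilyloxy)hexyl]phenol | C=C(C)[C@H](CCC(C)(C)O[Si](CC)(CC)CC)Cc1c(O)c(CO)c(OCC=C)cc1OCC=C
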